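Readings and results are simulated for substances that don't exist.

- Compare, in the north run at 3.00 h, what has left the solid with what has appeared as product: the solid substrate reads 81.4%, so 18.6% has left it, but target and isomer of the product together read 2.00%.

- north: solid substrate 1.5 M; the very flask that is asked about, followed so far
- flask: solid substrate 1.5 M; time 2.0 d

- north (time / h: solid substrate / %, target / %, isomer of the product / %): 3.00: 81.4, 1.2, 0.8; 6.00: 76.4, 6.1, 1.8; 10.0: 51.7, 27.7, 11.2; 15.0: 0.3, 66.4, 32.6; 20.0: 0.5, 64.0, 36.7; 25.0: 0, 63.8, 36.9

(scatter of a reading: 0.5 percentage points)

* at 2.0 d, what has stopped the reaction, if anything has (for what has run out or reacted, a solid counts together with what of it has only dissolved) (it is still moving / all of the solid substrate has reacted / forward and back rates have come level)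
* part of the solid substrate that has turned into other species by 2.0 d (what has only dissolved does not count)
* how much target there is at 2.0 d, in percent of the solid substrate charged
* how much isomer of the product there is at 2.0 d, in percent of the solid substrate charged

- as a solid, counted per litre of solution: solid substrate
- at the start none of the solid substrate is in solution
- what has only dissolved of solid substrate counts as not reacted
- the reaction counts as stopped when no species that holds the solid substrate changes by six tenths of a point or more over the second half of the time

- Try the bench rule first: what has left the solid has reacted. At 25.0 h the solid substrate reads 0%, so the rule calls the north run complete.
- Find the border of that rule with a ratio: divide what has left the solid but shows as no product by what has left the solid. This ratio is 0.892 at 3.00 h, 0.195 at 10.0 h and 0.00702 at 15.0 h, so trust the rule late and not early; read the shortfall in the mass balance as substrate merely dissolved.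
- Reckon the correction directly: take 100 points minus target minus isomer of the product as the unreacted remainder. Two readings enter it, so judge it against the remainder band, the scatter of that difference, 0.71 percentage points.
- Apply the band to the north run at 25.0 h: the two products overshoot the charge by 0.7 points, less than the band, so the remainder is zero within scatter.
- Commit for the flask at 2.0 d: the solid substrate has reacted completely, and the last split of the readings gives target 63.4% and isomer of the product 36.6%.
- Set beside this the forecast, which gives conversion 100%, target 63.5% and isomer of the product 36.5%, and parts from this reckoning on the stop with "forward and back rates have come level", on the ground that “An irreversible step would have kept going at that pace”.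
- The flask gives "all of the solid substrate has reacted" at 2.0 d, with conversion 100%, target 63.8% and isomer of the product 36.2%. The relaxation half-life of target and isomer of the product by their own step is 0.566 h, short against 2.0 d. The remainder of the flask at 2.0 d is 0 points, which lies inside the band. The same flask read at 12 h has a remainder of 37.5%, which is 52.8 bands, and there 37% of the charge is still present, solid or dissolved.

    starting material → target (k = 4.32 × 10⁻⁶ /s)
    solid substrate ⇌ starting material, rate k2*(cs2 - [starting material]) while solid is left; crystals form when [starting material] > cs2 (solubility = 0.290 M, k = 2.43 × 10⁻⁴ /s)
    starting material + target → 2 target (k = 7.79 × 10⁻⁴ /M/s)
    target ⇌ isomer of the product (K = 0.567, k = 1.23 × 10⁻⁴ /s)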